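## Structural features

Kanzonol E (14) is an achiral flavone. Ring A (benzene) is fused to ring C (the 4-pyranone O1, C2, C3, C4, C4a, C8a). C2 carries ring B, which is fused through C3' and C4'–O to ring D, a 2,2-dimethyl-2H-pyran, so the flavone sits para to the pyran oxygen. Ring A bears a free hydroxyl at C7 and a 3-methylbut-2-enyl (prenyl) chain at C6; C5 and C8 are unsubstituted. There is no stereocentre, and the only olefin of fixed geometry is the cis C=C inside ring D.

The fragile groups are the ortho-prenyl phenol (acid closes it to a chroman, iodine or quinones oxidise it) and the styrene-type olefin of ring D (adds acid and electrophiles). Both olefins exclude hydrogenolysis, hot iodine and Lewis-acid ether cleavage late in the route.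

The real difficulty is twofold. Ring C must be closed without acid or oxidant. The prenyl group must sit at C6 and not at C8 or on oxygen, which direct prenylation of a resorcinol ketone or a 7-hydroxyflavone does not deliver cleanly.

The key step exploits two features:
- **Ring C as three components.** C4 is a one-carbon unit between arene carbon C4a and the two-carbon unit C3–C2 that carries ring B, and O1 sits on C8a next to C4a. So C4 can be carbon monoxide, C3–C2 a terminal alkyne, and C4a/C8a–O1 an ortho-iodophenol.
- **Ring A as a symmetrical resorcinol.** Ring A is a 4,6-disubstituted resorcinol with a latent mirror plane through C8 and C5. O1 and the C7 hydroxyl are the two resorcinol oxygens; C4a and C6 are the two equivalent positions, each para to one oxygen and ortho to the other. A symmetrical 4,6-diiodoresorcinol therefore fixes the C6 regiochemistry whichever iodine is replaced first.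

## Logic of the disconnections

14 is cut at C4a–C4, C4–C3 and O1–C2, the three bonds ring C needs beyond the arene, into 6, 11 and carbon monoxide. In one sentence: ring C is assembled in the last step from ortho-iodophenol 6, carbon monoxide and terminal alkyne 11 by a palladium-catalysed carbonylative annulation. The cut removes the whole heterocycle and the A/B junction at once and leaves two benzenoid fragments of about equal size, with no protecting group on the C7 hydroxyl. The forward step must take up carbon monoxide before alkynylation, close 6-endo (via 13) and not 5-exo (from 12), and tolerate two free phenols and two olefins.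

6 is traced to 5 by cutting the two O–CH2 acetal bonds. The phenols must be masked while an arylmagnesium is present and free for the annulation. The forward step is an acetal cleavage that must not protonate the prenyl olefin next to the liberated phenol.

5 is cut at the aryl–CH2 bond of the prenyl chain, giving 3 and prenyl bromide. The reason for cutting here is symmetry: the two iodines of 3 are mirror-related, so a single iodine–magnesium exchange (via 4) can only give one constitution, and the remaining iodine is automatically the one needed at C4a. The gain is that the C6 versus C8 question disappears. The demand is mono-exchange and attack at the CH2 terminus of the allylic bromide.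

3 is cut at its two O–CH2 bonds to 2, and 2 at its two C–I bonds to 1. Positions 4 and 6 of 1 are each activated ortho/para by both oxygens. The forward iodination must stop at two iodines and avoid C2.

11 is cut at the C≡C bond to aldehyde 9 (one-carbon homologation through 10), and 9 is traced to nitrile 7 by partial reduction (through 8). Buying 7 means ring D is never built in the presence of the ring A phenol and prenyl chain. Both steps must leave the ring D olefin untouched.

## Other disconnections considered

Alternative 1: the first route to mind. Cut C2=C3 (aldol) and O1–C2. Forward, Claisen–Schmidt condensation of acetophenone A1 with aldehyde 9 would give 2'-hydroxychalcone A2, followed by oxidative cyclisation with iodine in hot DMSO.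
- A1 must come from prenylation of 2,4-dihydroxyacetophenone, where C3 (between the hydroxyls), C5 and the C4 oxygen compete.
- The free 4-hydroxyl would need protection for the aldol.
- The ring-closing step generates HI above 100 °C beside an ortho-prenyl phenol and the ring D olefin, so chroman formation and iodination are expected.
- The chosen plan settles the regiochemistry by symmetry and closes ring C under basic, non-oxidising conditions without protection in the last step.

Alternative 2: a double sigmatropic cascade. Cut the C6–CH2 bond of the prenyl chain and the C3'–C bond of ring D at once. Forward, heating bis-ether A3 would trigger an aromatic Claisen rearrangement of the 1,1-dimethylallyl ether on ring A, together with propargyl Claisen rearrangement, 1,5-hydrogen shift and oxa-6π electrocyclisation on ring B.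
- The ring B half is sound.
- In 7-allyloxychromones the C7–C8 bond has the higher double-bond character, so the [3,3] shift is expected to go to C8 and give the 8-prenyl isomer A4 rather than 14.
- Two different tertiary ethers on two phenols also require differentiating the hydroxyls, which costs steps.

Alternative 3: a late ortho-quinone methide. Cut the aryl–C and O–C bonds of ring D. Forward, condensation of diphenol A5 with 3-methylbut-2-enal at C3' would give quinone methide A6, which would close ring D by oxa-6π electrocyclisation.
- The ring B phenol is para to the electron-poor C2 of the pyranone and is the less nucleophilic arene.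
- C8 of ring A lies between two oxygens, so condensation is expected there, giving the angular pyranoflavone A7.
- A5 still contains the unsolved C6-prenyl problem, and ring D is available ready-made in 7. The step would attack the easier ring and leave the harder problem.

Key step: step 7

Assumption: 2,2-dimethyl-2H-chromene-6-carbonitrile (7) is taken as a purchasable building block; 14 has no stereocentre, and the E geometry drawn for transient 13 has no consequence for the product.

## Route

Step 1
Reactants: 1 resorcinol (benzene-1,3-diol)
Product: 2 4,6-diiodobenzene-1,3-diol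
Conditions: ICl (2.05 equiv), Et2O, 0 °C → rt; aq. Na2S2O3
Reagents that add atoms: iodine monochloride, ClI
Why: Electrophilic aromatic iodination; C4 and C6 are each para to one hydroxyl and ortho to the other, while C2 between the hydroxyls is the more hindered site, so two equivalents of ICl should give the symmetrical 4,6-diiodide.

Step 2
Reactants: 2 4,6-diiodobenzene-1,3-diol
Product: 3 1,5-diiodo-2,4-bis(methoxymethoxy)benzene
Conditions: MOMCl (2.5 equiv), iPr2NEt (3 equiv), CH2Cl2, 0 °C → rt
Reagents that add atoms: chloromethyl methyl ether, COCCl
Why: O-alkylation of both phenols as methoxymethyl acetals, which tolerate and chelate the organomagnesium of step 3; the mirror symmetry of 2 is kept.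

Step 3
Reactants: 3 1,5-diiodo-2,4-bis(methoxymethoxy)benzene
Product: 5 1-iodo-2,4-bis(methoxymethoxy)-5-(3-methylbut-2-en-1-yl)benzene, via arylmagnesium chloride 4 (not isolated)
Conditions: iPrMgCl·LiCl (1.05 equiv), THF, −40 °C; then CuI (10 mol %), prenyl bromide (1.3 equiv), −40 → 0 °C
Reagents that add atoms: prenyl bromide (1-bromo-3-methylbut-2-ene), CC(C)=CCBr
Why: Iodine–magnesium exchange with the LiCl-activated Grignard reagent, assisted by the ortho acetal oxygen, should stop after one exchange because the arylmagnesium ring is too electron-rich for a second, and the two iodines are mirror-related so only one constitution can form. Copper-catalysed allylic substitution at the unhindered CH2 terminus of prenyl bromide should then give the linear prenyl arene.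

Step 4
Reactants: 5 1-iodo-2,4-bis(methoxymethoxy)-5-(3-methylbut-2-en-1-yl)benzene
Product: 6 4-iodo-6-(3-methylbut-2-en-1-yl)benzene-1,3-diol
Conditions: 3 M aq. HCl, MeOH, 40 °C
Reagents that add atoms: none
Why: Acid-catalysed acetal exchange of both aryl methoxymethyl ethers with methanol; dilute acid at 40 °C should cleave the acetals faster than it protonates the trisubstituted olefin, and the aryl iodide is inert.

Step 5
Reactants: 7 2,2-dimethyl-2H-chromene-6-carbonitrile
Product: 9 2,2-dimethyl-2H-chromene-6-carbaldehyde, via aluminium aldiminate 8 (not isolated)
Conditions: iBu2AlH (1.2 equiv), toluene, −78 °C; then aq. potassium sodium tartrate, rt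
Reagents that add atoms: water, O
Why: Partial reduction of a nitrile; one hydride adds to give the N-aluminio aldimine 8, which resists further reduction at −78 °C and is hydrolysed to the aldehyde on work-up, and the ring D olefin is not hydroaluminated at this temperature.

Step 6
Reactants: 9 2,2-dimethyl-2H-chromene-6-carbaldehyde
Product: 11 6-ethynyl-2,2-dimethyl-2H-chromene, via diazoalkene 10 (not isolated)
Conditions: dimethyl (1-diazo-2-oxopropyl)phosphonate (1.3 equiv), K2CO3 (2 equiv), MeOH, 0 °C → rt
Reagents that add atoms: dimethyl (1-diazo-2-oxopropyl)phosphonate, COP(=O)(OC)C(=[N+]=[N-])C(C)=O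
Why: Ohira–Bestmann (Seyferth–Gilbert) homologation; methanolysis releases the diazomethylphosphonate anion, which olefinates 9 to diazoalkene 10, and loss of N2 with 1,2-hydrogen shift of the alkylidene carbene gives the terminal alkyne. The mild base leaves ring D untouched.

Step 7
Reactants: 6 4-iodo-6-(3-methylbut-2-en-1-yl)benzene-1,3-diol; 11 6-ethynyl-2,2-dimethyl-2H-chromene
Product: 14 kanzonol E (7-hydroxy-2-(2,2-dimethyl-2H-chromen-6-yl)-6-(3-methylbut-2-en-1-yl)-4H-chromen-4-one), via alkynone 12 (not isolated), via enaminone 13 (not isolated)
Conditions: PdCl2(dppf) (5 mol %), CO (20 atm), Et2NH, 100 °C; aq. NH4Cl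
Reagents that add atoms: carbon monoxide, [C-]#[O+]
Why: Zerovalent palladium, formed from PdCl2(dppf) in the amine, inserts into the C–I bond of 6, carbon monoxide inserts to give the aroyl–palladium species, and the acetylide of 11 (deprotonated by Et2NH) is transferred and reductively eliminated to give alkynone 12, in which C4a–C4 and C4–C3 are made. Et2NH then adds to 12 in a conjugate sense to give enaminone 13, and the phenol oxygen on C8a attacks the aminated carbon and expels Et2NH, which makes O1–C2 and completes ring C. The closest known reaction type is the palladium-catalysed carbonylative annulation of ortho-iodophenols with terminal alkynes to flavones (carbonylative Sonogashira coupling followed by cyclisation) in a secondary amine. Ring C is the only ring closed, by a 6-endo-trig oxa-Michael addition–elimination on 13; the competing 5-exo-dig attack on 12, which would give an aurone, should be suppressed because the amine converts the alkynone into the enaminone faster than the phenol adds. No stereocentre is formed, and the geometry of 13 is irrelevant because both substituents on the attacked carbon are exocyclic. The step needs carbonylative rather than direct coupling (which would end in a 2-arylbenzofuran); the electron-rich aryl–palladium intermediate should insert carbon monoxide quickly, the carbon monoxide pressure is high and no copper salt is present. It also needs selectivity between the two hydroxyls, which the substrate secures by geometry, since only the hydroxyl ortho to the new acyl group can reach the enaminone carbon, so the C7 hydroxyl stays free without protection. The prenyl and ring D olefins are out of reach of the palladated carbon and meet neither acid nor oxidant.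

## Compound list

1 | resorcinol (benzene-1,3-diol) | Oc1cccc(O)c1 | starting material
2 | 4,6-diiodobenzene-1,3-diol | Oc1cc(O)c(I)cc1I | intermediate
3 | 1,5-diiodo-2,4-bis(methoxymethoxy)benzene | COCOc1cc(OCOC)c(I)cc1I | intermediate
4 | [5-iodo-2,4-bis(methoxymethoxy)phenyl]magnesium chloride (LiCl complex, formed in step 3) | COCOc1cc(OCOC)c([Mg]Cl)cc1I | intermediate
5 | 1-iodo-2,4-bis(methoxymethoxy)-5-(3-methylbut-2-en-1-yl)benzene | COCOc1cc(OCOC)c(CC=C(C)C)cc1I | intermediate
6 | 4-iodo-6-(3-methylbut-2-en-1-yl)benzene-1,3-diol | CC(C)=CCc1cc(I)c(O)cc1O | intermediate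
7 | 2,2-dimethyl-2H-chromene-6-carbonitrile | CC1(C)C=Cc2cc(C#N)ccc2O1 | starting material
8 | N-(diisobutylaluminio) aldimine of 2,2-dimethyl-2H-chromene-6-carbaldehyde (formed in step 5) | CC(C)C[Al](CC(C)C)N=Cc1ccc2c(c1)C=CC(C)(C)O2 | intermediate
9 | 2,2-dimethyl-2H-chromene-6-carbaldehyde | O=Cc1ccc2c(c1)C=CC(C)(C)O2 | intermediate
10 | 6-(2-diazoethenyl)-2,2-dimethyl-2H-chromene (formed in step 6) | [N-]=[N+]=C=Cc1ccc2c(c1)C=CC(C)(C)O2 | intermediate
11 | 6-ethynyl-2,2-dimethyl-2H-chromene | C#Cc1ccc2c(c1)C=CC(C)(C)O2 | intermediate
12 | 1-[2,4-dihydroxy-5-(3-methylbut-2-en-1-yl)phenyl]-3-(2,2-dimethyl-2H-chromen-6-yl)prop-2-yn-1-one (formed in step 7) | CC(C)=CCc1cc(C(=O)C#Cc2ccc3c(c2)C=CC(C)(C)O3)c(O)cc1O | intermediate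
13 | (E)-3-(diethylamino)-1-[2,4-dihydroxy-5-(3-methylbut-2-en-1-yl)phenyl]-3-(2,2-dimethyl-2H-chromen-6-yl)prop-2-en-1-one (formed in step 7) | CCN(CC)/C(=C/C(=O)c1cc(CC=C(C)C)c(O)cc1O)c1ccc2c(c1)C=CC(C)(C)O2 | intermediate
14 | kanzonol E, 7-hydroxy-2-(2,2-dimethyl-2H-chromen-6-yl)-6-(3-methylbut-2-en-1-yl)-4H-chromen-4-one | CC(C)=CCc1cc2c(=O)cc(-c3ccc4c(c3)C=CC(C)(C)O4)oc2cc1O | target

## Step count and risks

Total: 7 steps. Longest linear sequence: 5 steps (steps 1, 2, 3, 4, 7). The alkyne branch (steps 5, 6) joins in step 7.

**Step 7 (key step).**
- Most likely failure: aminocarbonylation of the aroyl–palladium intermediate by the solvent amine, or direct alkynylation without carbon monoxide uptake followed by 5-endo cyclisation. Oxidative addition may also be slow, because under basic conditions the ring is a very electron-rich resorcinol phenoxide.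
- Fallback: sets out from 5 and 11 and comes back at 12, with no palladium or carbon monoxide. Iodine–magnesium exchange on 5 (iPrMgCl·LiCl) and quenching with DMF should give 2,4-bis(methoxymethoxy)-5-(3-methylbut-2-en-1-yl)benzaldehyde F1. Addition of the lithium acetylide of 11 (n-BuLi, THF, −78 °C) should give racemic 1-[2,4-bis(methoxymethoxy)-5-(3-methylbut-2-en-1-yl)phenyl]-3-(2,2-dimethyl-2H-chromen-6-yl)prop-2-yn-1-ol F2. MnO2 in CH2Cl2 should oxidise it to 1-[2,4-bis(methoxymethoxy)-5-(3-methylbut-2-en-1-yl)phenyl]-3-(2,2-dimethyl-2H-chromen-6-yl)prop-2-yn-1-one F3. Acetal cleavage as in step 4 should release 12, which in Et2NH should close through 13 to 14.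

**Step 3.**
- Most likely failure: attack of the arylcopper at the tertiary terminus of the allylic bromide (branched, reverse-prenyl connectivity), or a second exchange at the remaining iodine, because allylic substitution regiochemistry depends on the copper species.
- Fallback: sets out from 3 and comes back at 5. The same exchange followed by allyl bromide, where both termini are identical, should give 1-iodo-2,4-bis(methoxymethoxy)-5-(prop-2-en-1-yl)benzene F4. Cross-metathesis with 2-methylbut-2-ene (second-generation Grubbs catalyst, CH2Cl2, 40 °C) should convert the allyl group into the prenyl group of 5.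

**Step 4.**
- Most likely failure: acid-catalysed addition of the freed phenol (or of methanol) to the prenyl olefin during acetal cleavage, closing a 2,2-dimethylchroman, because the tertiary cation is readily formed.
- Fallback: sets out from 3 and comes back at 6. 1-Iodo-2,4-bis(methoxymethoxy)-5-(prop-2-en-1-yl)benzene F4, whose monosubstituted olefin is much harder to protonate, is deprotected with HCl in MeOH to 4-iodo-6-(prop-2-en-1-yl)benzene-1,3-diol F5. The cross-metathesis with 2-methylbut-2-ene is then run on F5 under neutral conditions to give 6.

**Step 1.**
- Most likely failure: iodination at C2 (giving 2,4-diiodo or 2,4,6-triiodo patterns), because the free resorcinol is activated at all three positions.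
- Fallback: sets out from 1 and comes back at 3. 1 is first converted into 1,3-bis(methoxymethoxy)benzene F6 (MOMCl, iPr2NEt), and F6 is iodinated twice with N-iodosuccinimide in MeCN. C2 is then shielded by two flanking acetal groups, so substitution should stop at C4 and C6.

## Further compounds

F1 | step 7 | 2,4-bis(methoxymethoxy)-5-(3-methylbut-2-en-1-yl)benzaldehyde | COCOc1cc(OCOC)c(CC=C(C)C)cc1C=O
F2 | step 7 | 1-[2,4-bis(methoxymethoxy)-5-(3-methylbut-2-en-1-yl)phenyl]-3-(2,2-dimethyl-2H-chromen-6-yl)prop-2-yn-1-ol (racemic) | COCOc1cc(OCOC)c(CC=C(C)C)cc1C(O)C#Cc1ccc2c(c1)C=CC(C)(C)O2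
F3 | step 7 | 1-[2,4-bis(methoxymethoxy)-5-(3-methylbut-2-en-1-yl)phenyl]-3-(2,2-dimethyl-2H-chromen-6-yl)prop-2-yn-1-one | COCOc1cc(OCOC)c(CC=C(C)C)cc1C(=O)C#Cc1ccc2c(c1)C=CC(C)(C)O2
F4 | step 3 | 1-iodo-2,4-bis(methoxymethoxy)-5-(prop-2-en-1-yl)benzene | COCOc1cc(OCOC)c(CC=C)cc1I
F5 | step 4 | 4-iodo-6-(prop-2-en-1-yl)benzene-1,3-diol | C=CCc1cc(I)c(O)cc1O
F6 | step 1 | 1,3-bis(methoxymethoxy)benzene | COCOc1cccc(OCOC)c1
A1 | alternative 1 | 1-[2,4-dihydroxy-5-(3-methylbut-2-en-1-yl)phenyl]ethan-1-one | CC(=O)c1cc(CC=C(C)C)c(O)cc1O
A2 | alternative 1 | (E)-1-[2,4-dihydroxy-5-(3-methylbut-2-en-1-yl)phenyl]-3-(2,2-dimethyl-2H-chromen-6-yl)prop-2-en-1-one | CC(C)=CCc1cc(C(=O)/C=C/c2ccc3c(c2)C=CC(C)(C)O3)c(O)cc1O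
A3 | alternative 2 | 7-[(2-methylbut-3-en-2-yl)oxy]-2-{4-[(2-methylbut-3-yn-2-yl)oxy]phenyl}-4H-chromen-4-one | C=CC(C)(C)Oc1ccc2c(=O)cc(-c3ccc(OC(C)(C)C#C)cc3)oc2c1
A4 | alternative 2 | 7-hydroxy-2-(2,2-dimethyl-2H-chromen-6-yl)-8-(3-methylbut-2-en-1-yl)-4H-chromen-4-one | CC(C)=CCc1c(O)ccc2c(=O)cc(-c3ccc4c(c3)C=CC(C)(C)O4)oc12
A5 | alternative 3 | 7-hydroxy-2-(4-hydroxyphenyl)-6-(3-methylbut-2-en-1-yl)-4H-chromen-4-one | CC(C)=CCc1cc2c(=O)cc(-c3ccc(O)cc3)oc2cc1O
A6 | alternative 3 | ring B ortho-quinone methide, 7-hydroxy-2-[3-(3-methylbut-2-en-1-ylidene)-4-oxocyclohexa-1,5-dien-1-yl]-6-(3-methylbut-2-en-1-yl)-4H-chromen-4-one | CC(C)=CCc1cc2c(=O)cc(C3=CC(=CC=C(C)C)C(=O)C=C3)oc2cc1O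
A7 | alternative 3 | angular pyranoflavone, 2-(4-hydroxyphenyl)-8,8-dimethyl-6-(3-methylbut-2-en-1-yl)-4H,8H-pyrano[2,3-h]chromen-4-one | CC(C)=CCc1cc2c(=O)cc(-c3ccc(O)cc3)oc2c2C=CC(C)(C)Oc12
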